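You are about to repeat a run in which a free catalyst joins a dissolving solid and a dissolving gas into target.

    gas phase ⇌ dissolved gas, rate k1*(csat - [dissolved gas]) (k1 = 0.077 /s, csat = 200 mM)
    starting material + dissolved gas + free catalyst ⇌ free catalyst + target (K2 = 2.6 /M, k2 = 390 /M²/s)
    free catalyst → spent catalyst (k3 = 1.8 × 10⁻⁵ /s)
    solid substrate ⇌ starting material, rate k4*(cs4 - [starting material]) while solid is left; crystals form when [starting material] > cs4 (cs4 = 1.3 M, k4 = 0.026 /s)

solid substrate 1.5 M; gas phase 200 mM (held); free catalyst 0.11 mol%; time 40 s

- given per volume of solution although it is solid: solid substrate
- at the start none of the gas is dissolved
- at the start none of the solid substrate is in solution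
- run time (flask): 40 s

- target at 40 s, in percent of the solid substrate charged
- the change that raises the amount of target at 40 s, in percent of the solid substrate charged most ("none" if none brings more than 2 percentage points) (epsilon / theta / zeta / beta / none)
- amount of target at 40 s, in percent of the solid substrate charged, after theta

- epsilon: doubling the transfer coefficient of step 1, all else as stated
- theta: doubling the saturation concentration of gas phase, all else as stated
- zeta: doubling the amount of free catalyst, all else as stated
- beta: doubling the solubility in step 4, all else as stated

The free catalyst stands at 1.65 mM. I carry it in the lag time, the equilibrium constant divided by the product of the rate constant and c(free catalyst), 4.04 s: the target trails its equilibrium value, the equilibrium constant times c(starting material) times c(dissolved gas), by what it gains in that time. The gas fills with a time of 13.0 s and the solid with 38.5 s, so I treat the catalysed step as a quasi-equilibrium, because the lag time is shorter than both.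

Two extreme flasks can then be solved in the head. In the first, whatever the reaction takes is replaced at once, so at 40 s the solution holds c(starting material) 0.841 M and c(dissolved gas) 0.191 M, and the target reaches 27.8 %. In the second, nothing taken is replaced, so the target comes out of those same two amounts and reaches 8.28 %. Drawing the solution down quickens both transfers, so the real flask lies between them.

As a judgement, not a derivation, I take the geometric mean, 15.2 %. After theta c(dissolved gas) in the extremes is 0.382 M, and the first extreme at that value adds up to 1.67 M of starting material and target, above the charge of 1.5 M. So I cap it by setting starting material plus target equal to the charge, which gives 49.8 %. The second extreme gives 15.6 %, and the mean of the pair is 27.8 %. Ranking the changes by the first extreme, with starting material plus target capped at the charge, gives theta.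

The forecast gave 13.7 % (range 12.5 % to 15 %), theta, and 24.9 % after theta (range 22.5 % to 27 %), and says of its way: “I stepped the balances by hand”. My two figures stand higher than its own.

The simulation gives 13.8 %, theta with a gain of 11 percentage points, and 24.8 %. In this flask at 40.0 s, starting material 47.2 % and dissolved gas 0.123 M put the equilibrium value 1.4 points above the target, and the lag time times the average rise gives 1.4 points. The neighbouring flask charged with 0.044 mol% has a lag time of 10.1 s, and with its own average rise that gives 3.1 points. That neighbouring flask reads target 12.3 %, starting material 47.9 % and dissolved gas 0.126 M, so its target stands 3.4 points below equilibrium.

The rate constants were set for the occasion; the result is computed.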